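## Structural features

The target is a (2S)-flavan: a phloroglucinol-type benzene (ring A) fused to a dihydropyran (ring C) whose C2 carries the unsubstituted phenyl ring B. Ring A bears OMe at C5, OH at C7 and, at C8 between O1 and the C7 oxygen, a benzofuran-2-yl group (furan ring D, benzo ring E, primed atoms). C2 is the only stereocentre and has no stereogenic neighbour; it is benzylic and bound to O1, so it can ionise under strong acid (ring opening, racemisation) or be cleaved by hydrogenolysis. The fragile parts are the two electron-rich arenes (ring A and the resorcinol-type ring E, open to oxidation and to electrophiles at C6, C3′ and C7′), the benzylic C2–O1 ether and the two free phenols. The real difficulty is regiochemical, not stereochemical. Ring A needs C8 told apart from C6 and the C7 oxygen told apart from the C5 oxygen. Ring E carries OMe (C4′), Me (C5′), OH (C6′) and H (C7′) on four contiguous carbons, with two oxygens that must end in different states. The key step uses exactly this C4′–C7′ unit: it is laid onto the C3a′–C7a′ edge of an existing furan, C4′ and C7′ coming from a furylketene and C5′ (Me) and C6′ (O) from a 1-siloxypropyne, so the ring is born with free OH at C4′ and a silyl ether at C6′.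

## Logic of the disconnections

27 ⇒ 25 (through 26). Cut: the O–Si bond at C6′ and the O–CH2 acetal bond at the C7 oxygen. Reason: the two phenols are the most oxidisable and most acidic sites and would intercept ketenes and alkylating agents, so they are revealed last. Gain: every earlier compound is a neutral ether that can be chromatographed. Demand: both groups must fall in one flask (fluoride, then dilute protic acid in an alcohol) without touching the aryl methyl ethers or ionising the C2–O1 bond.

25 ⇒ 24. Cut: the O–CH3 bond at C4′. Reason: the annulation delivers the C4′ oxygen as the only free hydroxyl of 24 while the C6′ oxygen is born silylated, so one alkylation fixes the OMe/OH pattern of ring E. Gain: no selectivity problem between the two ring E oxygens. Demand: a base weak enough to leave the aryl silyl ether in place.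

24 ⇒ 16 + 19. Cut: C7′–C7a′, C4′–C5′, C6′–C7′ and C4′–C3a′, which removes all of ring E except the furan edge. Reason: the four contiguous substituents map onto a two-carbon ketene unit and a polarised two-carbon alkyne, so the substitution pattern follows from polarity and not from aromatic substitution. Gain: a 2-arylbenzofuran with a fully differentiated benzo ring becomes a 2,5-disubstituted furan and a three-carbon alkyne; no stereocentre is involved. Demand: one orientation in the ketene–alkyne cycloaddition, and tolerance of ultraviolet light and about 80 °C. For that reason 16 carries no O–H group, and the small acetal at the C7 oxygen is kept because it does not hinder the C8 coupling and leaves in the same flask as the silyl group at the end.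

19 ⇒ 17 (through 18). Cut: the O–Si bond and the bond between the two alkyne carbons, one of which is a one-carbon insert. Reason: the ynolate is the homologue of a two-carbon ester. Gain: the alkyne comes in one operation from a bulk ester. Demand: O-silylation, not C-silylation, which the bulky silyl group provides.

16 ⇒ 14 (through 15). Cut: the C=N2 bond. Reason: the diazo carbon is taken as the methyl carbon of a methyl ketone, so the acyl unit arrives complete and no acid chloride has to be treated with a volatile, explosive diazoalkane. Gain: two functional-group steps fewer and the most hazardous reagent of the classical approach avoided. Demand: activation of the single enolisable position before diazo transfer.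

14 ⇒ 10 + 11 (through 12 and 13). Cut: the bond from C8 to the furan α-carbon. Reason: the bromofuran already holds the acetyl group, so nothing has to be adjusted after the coupling. Gain: the flavan and the furan are made separately. Demand: coupling at a carbon flanked by two oxygens with an organometallic that tolerates a ketone, hence zinc.

10 ⇒ 9. Cut: C8–I. Reason: the halogen marks the site of the later C–C bond. Demand: C8 must react in preference to C6.

9 ⇒ 8. Cut: O1–C2. Reason: ring C closes by displacement at the carbinol carbon by the ortho phenol. Gain: the stereocentre becomes that of an acyclic benzylic alcohol. Demand: clean inversion, so the carbinol must be (R).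

8 ⇒ 7. Cut: the C–H bond at the carbinol carbon. Reason: an aryl ketone flanked by phenyl and a primary alkyl chain is an ideal case for catalytic enantioselective reduction. Demand: tolerance of the free phenol.

7 ⇒ 6 ⇒ 4 + 5. Cut: after C3–C4 (flavan numbering) is written as an alkene, the Cα=Cβ bond of the enone. Reason: aldol condensation joins ring A to the phenyl ketone in one step. Gain: two simple aromatic pieces. Demand: the acetal must survive hydroxide, and the hydrogenation must stop at the saturated ketone.

4 ⇒ 3 ⇒ 1 (through 2). Cut: the acetal O–CH2 bond at the para oxygen, then the ring–CHO bond. Reason: the formyl group differentiates the two hydroxyls of 1 (one becomes chelated) and the two ring positions. Demand: formylation para to a hydroxyl, not between the two hydroxyls, and protection of only the unchelated hydroxyl.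

## Other disconnections considered

Alternative 1: Cut: ring D at C3′–C3a′ and O1′–C2′, giving the 8-acetylflavan A2 and the O-arylhydroxylamine A3, which already holds the three ring E substituents. Forward key step: acid-promoted condensation of A2 with A3 to the O-aryl oxime ether, tautomerisation, a [3,3] shift that forms C3′–C3a′, and closure of the freed phenol oxygen onto C2′ with loss of the nitrogen atom, giving A1. In favour: no diazo compound and no ultraviolet photolysis, so on hazard it is the better plan. The ring E oxygens arrive already as OMe and silyl ether, so no methylation follows the key step; on the number of steps after the key step it is at least the equal of the chosen plan. Against: A3 has two free ortho positions, one next to OMe and one next to the siloxy group, and only the shift towards the first gives the target pattern. A3 is a 1,3,4,5-tetrasubstituted benzene with three different oxygens that needs its own synthesis, so the ring E problem is moved and not solved. A2 requires C8 acylation with the same C6/C8 question as step 7, and its ketone, flanked by two ortho oxygens, should condense slowly. Strong acid also endangers the aryl silyl ether and the C2–O1 bond, and the final benzyl removal by hydrogenolysis competes with the benzylic ring ether. Comparison: structurally this plan forms the smaller ring and leaves the hard ring to a separate sequence; mechanistically its regiochemistry rests on a weak steric bias, whereas in the chosen plan it follows from the polarity of ketene and alkyne; in step economy it is probably no shorter once A3 is counted.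

Alternative 2: Cut: O1–C8a and C8–I. Forward key step: excess hindered lithium amide removes the C8 proton of the fluoroarene carbinol A5, fluoride loss gives the aryne A6, the tethered alkoxide adds at C8a to close ring C, and an electrophilic iodine quench of the C8 anion gives A4, which is the same compound as 10. In favour: the iodine can only arrive at C8, which is better than the electrophilic iodination of step 7. The carbinol oxygen becomes O1 with retention, so no phosphine or azodicarboxylate is needed; the carbinol must then be (S), obtained with the enantiomeric reduction catalyst, which is equal in effort. One step replaces steps 6 and 7. Against: it needs a ring A building block with fluorine at the future C8a, which is not an obvious catalogue compound, so steps return at the front. The C6 proton of A5 is also acidified by two oxygens and its removal would waste base and lead to iodine at C6. The plan does not address ring E at all. Comparison: this is complementary and not competing; it ends at 10 and would still need steps 8 to 13. On mechanism it is the more certain way to C8 selectivity; on structure and overall step economy it offers no clear gain.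

Alternative 3: Cut: ring C at C3–C4 and O1–C2, giving the hydroxymethyl phenol A8 and styrene A9. Forward key step: a confined chiral Brønsted acid dehydrates A8 to the ortho-quinone methide A10, which adds A9 across its methylene carbon and carbonyl oxygen to give A7. In favour: it is the most convergent plan. Ring C and the stereocentre are made in the last skeletal step from an achiral precursor by a catalyst with only a small molecule lost, which on paper is better step and atom economy than the chosen plan. Against: A9 is an unactivated partner. A10 is very electron-rich and carries the large benzofuranyl group next to the oxygen where the chiral acid must bind, so rate and enantiocontrol are both doubtful. The nucleophilic C3′ and C7′ positions of the benzofuran can add to A10 and give oligomers. A8 needs the finished benzofuran on a ring A with four different substituents, so a ring E construction is still required before it. The two benzyl ethers must finally be removed by hydrogenolysis next to a benzylic ring ether. Comparison: structurally it postpones the stereocentre, which is attractive; mechanistically its enantiocontrol depends on catalyst fit to a bulky substrate, whereas the chosen plan differentiates phenyl from a primary alkyl chain in a ketone reduction, a far more dependable situation; its step economy is better only if the late cycloaddition performs.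

Key step: step 11

Remark: C2 is read as (S) (priority O1 > phenyl > C3 > H) and is taken as the only stereogenic element, because the C8–C2′ bond to the five-membered ring D has only O and H as ortho neighbours on the furan side and should rotate freely.

## Route

Step 1
Reactants: 1 5-methoxyresorcinol
Product: 3 2,4-dihydroxy-6-methoxybenzaldehyde, via iminium chloride 2 (not isolated)
Conditions: POCl3, DMF, MeCN, 0 → 25 °C; then H2O, 50 °C
Reagents that add atoms: N,N-dimethylformamide, CN(C)C=O; water, O
Why: Vilsmeier–Haack formylation; the chloroiminium ion should attack the position para to one hydroxyl and ortho to the other hydroxyl and the methoxy group (two equivalent sites) in preference to the position between the hydroxyls, and hydrolysis of 2 releases the aldehyde.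

Step 2
Reactants: 3 2,4-dihydroxy-6-methoxybenzaldehyde
Product: 4 2-hydroxy-6-methoxy-4-(methoxymethoxy)benzaldehyde
Conditions: CH2(OMe)2, AcCl, ZnBr2 (cat.), toluene, 25 °C; then 3, iPr2NEt, THF, 0 → 25 °C
Reagents that add atoms: chloromethyl methyl ether, COCCl (made in the flask from dimethoxymethane, COCOC, and acetyl chloride, CC(=O)Cl)
Why: O-alkylation with an α-chloro ether; the C2 hydroxyl is held in a hydrogen bond to the formyl group, so one equivalent should alkylate only the more acidic, unchelated C4 hydroxyl, and using the chloro ether as a freshly made solution avoids handling the neat carcinogen.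

Step 3
Reactants: 4 2-hydroxy-6-methoxy-4-(methoxymethoxy)benzaldehyde; 5 acetophenone
Product: 6 (E)-3-[2-hydroxy-6-methoxy-4-(methoxymethoxy)phenyl]-1-phenylprop-2-en-1-one
Conditions: KOH, EtOH/H2O, 25 → 40 °C; then AcOH to pH 6
Reagents that add atoms: none
Why: Claisen–Schmidt aldol condensation; the enolate of 5 adds to the aldehyde and E1cB dehydration gives the conjugated (E)-enone, the acetal is inert to hydroxide, and stopping the quench at pH 6 avoids acid-induced closure to a flavylium salt.

Step 4
Reactants: 6 (E)-3-[2-hydroxy-6-methoxy-4-(methoxymethoxy)phenyl]-1-phenylprop-2-en-1-one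
Product: 7 3-[2-hydroxy-6-methoxy-4-(methoxymethoxy)phenyl]-1-phenylpropan-1-one
Conditions: H2 (1 atm), 5% Pd/C, Ph2S (cat.), EtOAc, 25 °C
Reagents that add atoms: none
Why: Catalytic hydrogenation of the conjugated C=C bond; sulfur-moderated Pd/C at atmospheric pressure should stop at the saturated ketone without reducing the aryl ketone or cleaving the acetal.

Step 5
Reactants: 7 3-[2-hydroxy-6-methoxy-4-(methoxymethoxy)phenyl]-1-phenylpropan-1-one
Product: 8 2-[(3R)-3-hydroxy-3-phenylpropyl]-3-methoxy-5-(methoxymethoxy)phenol
Conditions: (S)-2-methyl-CBS-oxazaborolidine (15 mol %), BH3·SMe2 (2.2 equiv), THF, −20 °C; then MeOH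
Reagents that add atoms: none
Why: Corey–Bakshi–Shibata reduction; the first equivalent of borane turns the phenol into an aryloxyborane, and the oxazaborolidine–borane complex binds the ketone with phenyl as the large group and the primary alkyl chain as the small one, so the (S)-catalyst should deliver hydride to the face that gives the (R)-carbinol, as with other aryl alkyl ketones.

Step 6
Reactants: 8 2-[(3R)-3-hydroxy-3-phenylpropyl]-3-methoxy-5-(methoxymethoxy)phenol
Product: 9 (2S)-5-methoxy-7-(methoxymethoxy)flavan [(2S)-5-methoxy-7-(methoxymethoxy)-2-phenylchroman]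
Conditions: PPh3, DIAD, THF, 0 → 25 °C
Reagents that add atoms: none
Why: Intramolecular Mitsunobu etherification; the benzylic alcohol is activated as its oxyphosphonium ion and displaced by the ortho phenoxide in a 6-exo-tet SN2 reaction with inversion, which turns the (R)-carbinol into (S)-C2, and the unsubstituted phenyl ring gives little tendency to ionise.

Step 7
Reactants: 9 (2S)-5-methoxy-7-(methoxymethoxy)flavan
Product: 10 (2S)-8-iodo-5-methoxy-7-(methoxymethoxy)flavan
Conditions: NIS, MeCN, −20 → 0 °C, dark
Reagents that add atoms: N-iodosuccinimide, O=C1CCC(=O)N1I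
Why: Electrophilic aromatic iodination of a phloroglucinol triether; C6 and C8 are both doubly activated, but C6 is crowded by the C5 methoxy group (its methyl is pushed towards C6 by the C4 methylene) and by the acetal, whereas C8 has the unencumbered ring oxygen as one neighbour, which is the usual C8 preference of 5,7-dialkoxyflavans in halogenation.

Step 8
Reactants: 10 (2S)-8-iodo-5-methoxy-7-(methoxymethoxy)flavan; 11 2-acetyl-5-bromofuran
Product: 14 (2S)-8-(5-acetylfuran-2-yl)-5-methoxy-7-(methoxymethoxy)flavan, via arylmagnesium chloride 12 (not isolated), via arylzinc chloride 13 (not isolated)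
Conditions: iPrMgCl·LiCl, THF, 0 → 25 °C; ZnCl2, 0 °C; then 11, Pd(OAc)2 (2 mol %), SPhos (4 mol %), 25 → 50 °C
Reagents that add atoms: none
Why: Iodine–magnesium exchange assisted by the two ortho oxygens, transmetalation to zinc and Negishi cross-coupling; zerovalent palladium formed from Pd(OAc)2 and SPhos inserts into the C–Br bond of the electron-poor furan, the hindered but ketone-tolerant 13 transmetalates, and reductive elimination forms the C8–furan bond with the acetyl group already in place.

Step 9
Reactants: 14 (2S)-8-(5-acetylfuran-2-yl)-5-methoxy-7-(methoxymethoxy)flavan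
Product: 16 (2S)-8-[5-(diazoacetyl)furan-2-yl]-5-methoxy-7-(methoxymethoxy)flavan, via trifluoroacetyl diketone 15 (not isolated)
Conditions: LiN(SiMe3)2, THF, −78 °C; CF3CO2CH2CF3; 5% aq. HCl, 0 °C; then 4-AcNHC6H4SO2N3, Et3N, H2O (1 equiv), MeCN, 25 °C
Reagents that add atoms: 4-acetamidobenzenesulfonyl azide, CC(=O)Nc1ccc(cc1)S(=O)(=O)N=[N+]=[N-]
Why: Detrifluoroacetylative diazo transfer; the lithium enolate of the methyl ketone is acylated to the activated diketone 15, which accepts N2 from the sulfonyl azide and loses the trifluoroacetyl group as an N-acylsulfonamide, giving the terminal diazoketone without acid chloride or diazomethane and with one of the least shock-sensitive transfer reagents.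

Step 10
Reactants: 17 ethyl acetate
Product: 19 1-(triisopropylsiloxy)propyne, via lithium ynolate 18 (not isolated)
Conditions: CH2Br2, lithium 2,2,6,6-tetramethylpiperidide, THF, −78 °C; 17; LiN(SiMe3)2; n-BuLi, −78 → 25 °C; iPr3SiCl, −78 → 25 °C; distillation
Reagents that add atoms: dibromomethane, BrCBr; chlorotriisopropylsilane, CC(C)[Si](Cl)(C(C)C)C(C)C
Why: Kowalski ester homologation stopped at the ynolate; dibromomethyllithium adds to the ester, the derived dibromo enolate undergoes bromine–lithium exchange and a 1,2-shift of methyl to give 18, and the bulky silyl chloride traps 18 on oxygen, not carbon.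

Step 11
Reactants: 16 (2S)-8-[5-(diazoacetyl)furan-2-yl]-5-methoxy-7-(methoxymethoxy)flavan; 19 1-(triisopropylsiloxy)propyne
Product: 24 (2S)-8-[4-hydroxy-5-methyl-6-(triisopropylsiloxy)benzofuran-2-yl]-5-methoxy-7-(methoxymethoxy)flavan, via furylketene 20 (not isolated), via cyclobutenone 21 (not isolated), via dienylketene 22 (not isolated), via cyclohexadienone 23 (not isolated)
Conditions: 19 (2 equiv), degassed ClCH2CH2Cl, hν (medium-pressure Hg lamp, Pyrex), 25 °C; then 80 °C
Reagents that add atoms: none
Why: This is the second-generation Danheiser benzannulation (photochemical Wolff variant), the known reaction type for aryl and heteroaryl diazomethyl ketones with siloxyalkynes. Light expels N2 from 16 and the furyl group shifts to the carbene carbon (C7′–C7a′), giving furylketene 20. The electron-rich alkyne adds across the ketene C=C in a [2+2]: its nucleophilic methyl-bearing carbon attacks the electrophilic ketene carbonyl carbon (C4′–C5′) and its oxygen-bearing carbon bonds to the ketene CH (C6′–C7′), giving cyclobutenone 21. Heating opens 21 by reversible four-electron electrocyclic cleavage to dienylketene 22, and the isomer with the furyl group cis to the ketene is drained by the next step. Ring E closes by a thermal six-electron electrocyclization of 22 in which the ketene carbon bonds to the furan β-carbon (C4′–C3a′), and dienone 23 tautomerises to the aromatic phenol. No stereocentre is created in the product, since the sp3 centres of 21 and 23 are transient, and C2 is a remote spectator. The selectivities needed are the orientation of the [2+2], secured by the polarisation of siloxyalkyne and ketene, and the site of closure, secured because only one furan carbon adjoins the ketene-bearing position; excess 19 keeps alkyne capture ahead of ketene dimerisation. The acetal at the C7 oxygen offers no O–H to intercept the ketenes, and the two ring E oxygens emerge differentiated.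

Step 12
Reactants: 24 (2S)-8-[4-hydroxy-5-methyl-6-(triisopropylsiloxy)benzofuran-2-yl]-5-methoxy-7-(methoxymethoxy)flavan
Product: 25 (2S)-5-methoxy-8-[4-methoxy-5-methyl-6-(triisopropylsiloxy)benzofuran-2-yl]-7-(methoxymethoxy)flavan
Conditions: MeI, K2CO3, acetone, 40 °C
Reagents that add atoms: iodomethane, CI
Why: Williamson O-methylation of the only free phenol; K2CO3 in acetone should be mild enough to leave the aryl silyl ether and the acetal untouched, so the two ring E oxygens stay differentiated.

Step 13
Reactants: 25 (2S)-5-methoxy-8-[4-methoxy-5-methyl-6-(triisopropylsiloxy)benzofuran-2-yl]-7-(methoxymethoxy)flavan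
Product: 27 (2S)-8-(6-hydroxy-4-methoxy-5-methylbenzofuran-2-yl)-5-methoxyflavan-7-ol (CNP0000229.1), via desilylated phenol 26 (not isolated)
Conditions: Bu4NF, THF, 0 °C; then MeOH, 3 M aq. HCl, 45 °C
Reagents that add atoms: none
Why: Fluoride cleaves the aryl O–Si bond to give 26, and acid-catalysed acetal methanolysis in the same flask removes the methoxymethyl group; the aryl methyl ethers and, at this acidity, the C2–O1 bond of a flavan with an unactivated phenyl ring should survive, so (S)-C2 is untouched.

## Compound list

1 | 5-methoxyresorcinol (5-methoxybenzene-1,3-diol) | COc1cc(O)cc(O)c1 | starting material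
2 | [(2,4-dihydroxy-6-methoxyphenyl)methylidene]dimethyliminium chloride | C[N+](C)=Cc1c(O)cc(O)cc1OC.[Cl-] | intermediate
3 | 2,4-dihydroxy-6-methoxybenzaldehyde | COc1cc(O)cc(O)c1C=O | intermediate
4 | 2-hydroxy-6-methoxy-4-(methoxymethoxy)benzaldehyde | COCOc1cc(O)c(C=O)c(OC)c1 | intermediate
5 | acetophenone | CC(=O)c1ccccc1 | starting material
6 | (E)-3-[2-hydroxy-6-methoxy-4-(methoxymethoxy)phenyl]-1-phenylprop-2-en-1-one | O=C(/C=C/c1c(O)cc(OCOC)cc1OC)c1ccccc1 | intermediate
7 | 3-[2-hydroxy-6-methoxy-4-(methoxymethoxy)phenyl]-1-phenylpropan-1-one | O=C(CCc1c(O)cc(OCOC)cc1OC)c1ccccc1 | intermediate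
8 | 2-[(3R)-3-hydroxy-3-phenylpropyl]-3-methoxy-5-(methoxymethoxy)phenol | O[C@H](CCc1c(O)cc(OCOC)cc1OC)c1ccccc1 | intermediate
9 | (2S)-5-methoxy-7-(methoxymethoxy)flavan | COc1cc(OCOC)cc2c1CC[C@@H](c1ccccc1)O2 | intermediate
10 | (2S)-8-iodo-5-methoxy-7-(methoxymethoxy)flavan | COc1cc(OCOC)c(I)c2c1CC[C@@H](c1ccccc1)O2 | intermediate
11 | 2-acetyl-5-bromofuran [1-(5-bromofuran-2-yl)ethan-1-one] | CC(=O)c1ccc(Br)o1 | starting material
12 | [(2S)-5-methoxy-7-(methoxymethoxy)flavan-8-yl]magnesium chloride | COc1cc(OCOC)c([Mg]Cl)c2c1CC[C@@H](c1ccccc1)O2 | intermediate
13 | [(2S)-5-methoxy-7-(methoxymethoxy)flavan-8-yl]zinc chloride | COc1cc(OCOC)c([Zn]Cl)c2c1CC[C@@H](c1ccccc1)O2 | intermediate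
14 | (2S)-8-(5-acetylfuran-2-yl)-5-methoxy-7-(methoxymethoxy)flavan | COc1cc(OCOC)c(-c2ccc(o2)C(C)=O)c2c1CC[C@@H](c1ccccc1)O2 | intermediate
15 | 4,4,4-trifluoro-1-{5-[(2S)-5-methoxy-7-(methoxymethoxy)flavan-8-yl]furan-2-yl}butane-1,3-dione | COc1cc(OCOC)c(-c2ccc(o2)C(=O)CC(=O)C(F)(F)F)c2c1CC[C@@H](c1ccccc1)O2 | intermediate
16 | (2S)-8-[5-(diazoacetyl)furan-2-yl]-5-methoxy-7-(methoxymethoxy)flavan | COc1cc(OCOC)c(-c2ccc(o2)C(=O)C=[N+]=[N-])c2c1CC[C@@H](c1ccccc1)O2 | intermediate
17 | ethyl acetate | CCOC(C)=O | starting material
18 | lithium prop-1-yn-1-olate | CC#C[O-].[Li+] | intermediate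
19 | 1-(triisopropylsiloxy)propyne | CC#CO[Si](C(C)C)(C(C)C)C(C)C | intermediate
20 | 2-{5-[(2S)-5-methoxy-7-(methoxymethoxy)flavan-8-yl]furan-2-yl}ethen-1-one (furylketene) | COc1cc(OCOC)c(-c2ccc(o2)C=C=O)c2c1CC[C@@H](c1ccccc1)O2 | intermediate
21 | 4-{5-[(2S)-5-methoxy-7-(methoxymethoxy)flavan-8-yl]furan-2-yl}-2-methyl-3-(triisopropylsiloxy)cyclobut-2-en-1-one (both epimers at the ring CH) | COc1cc(OCOC)c(-c3ccc(o3)C4C(=O)C(C)=C4O[Si](C(C)C)(C(C)C)C(C)C)c2c1CC[C@@H](c1ccccc1)O2 | intermediate
22 | 4-{5-[(2S)-5-methoxy-7-(methoxymethoxy)flavan-8-yl]furan-2-yl}-2-methyl-3-(triisopropylsiloxy)buta-1,3-dien-1-one, furyl cis to the ketene carbon (dienylketene) | COc1cc(OCOC)c(-c3ccc(o3)\C=C(O[Si](C(C)C)(C(C)C)C(C)C)/C(C)=C=O)c2c1CC[C@@H](c1ccccc1)O2 | intermediate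
23 | 2-[(2S)-5-methoxy-7-(methoxymethoxy)flavan-8-yl]-5-methyl-6-(triisopropylsiloxy)-3aH-benzofuran-4-one (keto tautomer of 24, either configuration at C3a′) | COc1cc(OCOC)c(C3=CC4C(=O)C(C)=C(O[Si](C(C)C)(C(C)C)C(C)C)C=C4O3)c2c1CC[C@@H](c1ccccc1)O2 | intermediate
24 | (2S)-8-[4-hydroxy-5-methyl-6-(triisopropylsiloxy)benzofuran-2-yl]-5-methoxy-7-(methoxymethoxy)flavan | COc1cc(OCOC)c(-c2cc3c(O)c(C)c(O[Si](C(C)C)(C(C)C)C(C)C)cc3o2)c2c1CC[C@@H](c1ccccc1)O2 | intermediate
25 | (2S)-5-methoxy-8-[4-methoxy-5-methyl-6-(triisopropylsiloxy)benzofuran-2-yl]-7-(methoxymethoxy)flavan | COc1cc(OCOC)c(-c2cc3c(OC)c(C)c(O[Si](C(C)C)(C(C)C)C(C)C)cc3o2)c2c1CC[C@@H](c1ccccc1)O2 | intermediate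
26 | (2S)-8-(6-hydroxy-4-methoxy-5-methylbenzofuran-2-yl)-5-methoxy-7-(methoxymethoxy)flavan | COc1cc(OCOC)c(-c2cc3c(OC)c(C)c(O)cc3o2)c2c1CC[C@@H](c1ccccc1)O2 | intermediate
27 | (2S)-8-(6-hydroxy-4-methoxy-5-methylbenzofuran-2-yl)-5-methoxyflavan-7-ol | COc1cc(O)c(-c2cc3c(OC)c(C)c(O)cc3o2)c2c1CC[C@@H](c1ccccc1)O2 | target

## Step count and least certain steps

Total step count: 13. Longest linear sequence: 12 (steps 1 to 9 and 11 to 13); step 10 is a one-step side branch.

Step 11 (key step). Most likely to go wrong: competing light absorption and secondary photochemistry of the 2-aryl-5-acylfuran chromophore and of the benzofuran product, and capture of ketenes 20 and 22 by the phenol as it forms (ester formation), both of which would stall conversion. Fallback: ring E is built first on a small furan and the C8–C2′ bond is made last. Purchased 4,4,4-trifluoro-1-(furan-2-yl)butane-1,3-dione F1 should give 2-diazo-1-(furan-2-yl)ethanone F2 by diazo transfer with the sulfonyl azide and Et3N of step 9; F2 is a small diazoketone to be kept in solution. F2 and 19 under the conditions of step 11 should give 5-methyl-6-(triisopropylsiloxy)benzofuran-4-ol F3, and methylation as in step 12 gives 4-methoxy-5-methyl-6-(triisopropylsiloxy)benzofuran F4. Deprotonation of F4 at C2 with n-BuLi (THF, −78 °C) and ZnCl2 gives [4-methoxy-5-methyl-6-(triisopropylsiloxy)benzofuran-2-yl]zinc chloride F5, which is coupled with 10 under the palladium conditions of step 8. This sets out from 19 and 10 and comes back to the route at 25, bypassing 14, 16 and 24.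

Step 7. Most likely to go wrong: insufficient discrimination between C8 and C6, or double iodination, because both positions are flanked by two oxygens. Fallback: directed ortho-metalation in place of electrophilic substitution. n-BuLi (THF, 0 °C) should remove the C8 proton of 9, which lies between the acetal oxygen and the in-plane lone pair of O1, whereas the lone pair of the C5 methoxy group points away from C6. This gives (2S)-8-lithio-5-methoxy-7-(methoxymethoxy)flavan F6, and ZnCl2 converts F6 into 13, which is coupled with 11 as in step 8. This sets out from 9 and comes back at 13, bypassing 10 and 12.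

Step 10. Most likely to go wrong: deprotonation of the small, enolisable ester by the amide base or the carbenoid (self-condensation) in competition with addition, and loss of the volatile, moisture-sensitive product on isolation. Fallback: oxidation of an acetylide in place of ester homologation. Purchased 1-propynyllithium F7 is treated with lithium tert-butyl peroxide F8 (from anhydrous tert-butyl hydroperoxide and LiN(SiMe3)2, THF, −78 → 0 °C); oxygen transfer should give 18, which is silylated with iPr3SiOTf. This does not set out from a numbered compound: F7 replaces 17, and the route is rejoined at 18.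

Step 8. Most likely to go wrong: slow or incomplete iodine–magnesium exchange on the electron-rich ring, attack of residual arylmagnesium on the acetyl group of 11, or slow transmetalation of the doubly ortho-substituted arylzinc leading to homocoupling. Fallback: Suzuki–Miyaura coupling with reversed polarity. 10 and purchased 5-formylfuran-2-boronic acid F9 (Pd(OAc)2, SPhos, K3PO4, THF/H2O, 40 °C) should give 5-[(2S)-5-methoxy-7-(methoxymethoxy)flavan-8-yl]furan-2-carbaldehyde F10. MeMgBr (THF, −78 °C) gives (2S)-8-[5-(1-hydroxyethyl)furan-2-yl]-5-methoxy-7-(methoxymethoxy)flavan F11 as a mixture of carbinol epimers, and MnO2 (CH2Cl2) oxidises F11 to 14. This sets out from 10 and comes back at 14.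

Step 1. Most likely to go wrong: formylation between the two hydroxyls in place of the position next to the methoxy group, or double formylation, giving an isomer that is hard to separate. Fallback: a symmetrical aldehyde is desymmetrised instead. Purchased 2,4,6-trihydroxybenzaldehyde F12 is protected at its unchelated para hydroxyl as in step 2 to give 2,6-dihydroxy-4-(methoxymethoxy)benzaldehyde F13. One of the two equivalent ortho hydroxyls of F13 is then methylated (MeI, 1 equiv, K2CO3, acetone); the remaining hydroxyl is deactivated by its hydrogen bond to the formyl group. This replaces 1 to 3 and comes back at 4.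

## Further compounds

F1 | step 11 | 4,4,4-trifluoro-1-(furan-2-yl)butane-1,3-dione (purchased) | O=C(CC(=O)C(F)(F)F)c1ccco1
F2 | step 11 | 2-diazo-1-(furan-2-yl)ethanone | [N-]=[N+]=CC(=O)c1ccco1
F3 | step 11 | 5-methyl-6-(triisopropylsiloxy)benzofuran-4-ol | Cc1c(O)c2ccoc2cc1O[Si](C(C)C)(C(C)C)C(C)C
F4 | step 11 | 4-methoxy-5-methyl-6-(triisopropylsiloxy)benzofuran | COc1c(C)c(O[Si](C(C)C)(C(C)C)C(C)C)cc2occc12
F5 | step 11 | [4-methoxy-5-methyl-6-(triisopropylsiloxy)benzofuran-2-yl]zinc chloride | COc1c(C)c(O[Si](C(C)C)(C(C)C)C(C)C)cc2oc([Zn]Cl)cc12
F6 | step 7 | (2S)-8-lithio-5-methoxy-7-(methoxymethoxy)flavan | COc1cc(OCOC)c([Li])c2c1CC[C@@H](c1ccccc1)O2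
F7 | step 10 | 1-propynyllithium (purchased) | [Li]C#CC
F8 | step 10 | lithium tert-butyl peroxide | CC(C)(C)O[O-].[Li+]
F9 | step 8 | 5-formylfuran-2-boronic acid (purchased) | O=Cc1ccc(o1)B(O)O
F10 | step 8 | 5-[(2S)-5-methoxy-7-(methoxymethoxy)flavan-8-yl]furan-2-carbaldehyde | COc1cc(OCOC)c(-c2ccc(o2)C=O)c2c1CC[C@@H](c1ccccc1)O2
F11 | step 8 | (2S)-8-[5-(1-hydroxyethyl)furan-2-yl]-5-methoxy-7-(methoxymethoxy)flavan (both carbinol epimers) | COc1cc(OCOC)c(-c2ccc(o2)C(C)O)c2c1CC[C@@H](c1ccccc1)O2
F12 | step 1 | 2,4,6-trihydroxybenzaldehyde (purchased) | O=Cc1c(O)cc(O)cc1O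
F13 | step 1 | 2,6-dihydroxy-4-(methoxymethoxy)benzaldehyde | COCOc1cc(O)c(C=O)c(O)c1
A1 | alternative 1 | (2S)-7-benzyloxy-5-methoxy-8-[4-methoxy-5-methyl-6-(triisopropylsiloxy)benzofuran-2-yl]flavan | COc1cc(OCc2ccccc2)c(-c2cc3c(OC)c(C)c(O[Si](C(C)C)(C(C)C)C(C)C)cc3o2)c2c1CC[C@@H](c1ccccc1)O2
A2 | alternative 1 | (2S)-8-acetyl-7-benzyloxy-5-methoxyflavan | COc1cc(OCc2ccccc2)c(C(C)=O)c2c1CC[C@@H](c1ccccc1)O2
A3 | alternative 1 | O-[3-methoxy-4-methyl-5-(triisopropylsiloxy)phenyl]hydroxylamine | NOc1cc(OC)c(C)c(O[Si](C(C)C)(C(C)C)C(C)C)c1
A4 | alternative 2 | (2S)-8-iodo-5-methoxy-7-(methoxymethoxy)flavan (identical with 10) | COc1cc(OCOC)c(I)c2c1CC[C@@H](c1ccccc1)O2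
A5 | alternative 2 | (1S)-3-[2-fluoro-6-methoxy-4-(methoxymethoxy)phenyl]-1-phenylpropan-1-ol | O[C@@H](CCc1c(F)cc(OCOC)cc1OC)c1ccccc1
A6 | alternative 2 | lithium (1S)-3-[6-methoxy-4-(methoxymethoxy)-2,3-didehydrophenyl]-1-phenylpropan-1-olate (C8–C8a aryne) | COC1=C(CC[C@H]([O-])c2ccccc2)C#CC(OCOC)=C1.[Li+]
A7 | alternative 3 | (2S)-7-benzyloxy-8-(6-benzyloxy-4-methoxy-5-methylbenzofuran-2-yl)-5-methoxyflavan | COc1cc(OCc2ccccc2)c(-c2cc3c(OC)c(C)c(OCc4ccccc4)cc3o2)c2c1CC[C@@H](c1ccccc1)O2
A8 | alternative 3 | 3-benzyloxy-2-(6-benzyloxy-4-methoxy-5-methylbenzofuran-2-yl)-6-(hydroxymethyl)-5-methoxyphenol | COc1cc(OCc2ccccc2)c(-c2cc3c(OC)c(C)c(OCc4ccccc4)cc3o2)c(O)c1CO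
A9 | alternative 3 | styrene | C=Cc1ccccc1
A10 | alternative 3 | 3-benzyloxy-2-(6-benzyloxy-4-methoxy-5-methylbenzofuran-2-yl)-5-methoxy-6-methylidenecyclohexa-2,4-dien-1-one (ortho-quinone methide) | COC1=CC(OCc2ccccc2)=C(-c2cc3c(OC)c(C)c(OCc4ccccc4)cc3o2)C(=O)C1=C
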